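## The problem

The target is a (2S)-flavanone: a pyranone ring (O1–C2–C3–C4–C4a–C8a) fused to a phloroglucinol-type A ring carrying three different groups (5-OH, 7-OMe, 8-prenyl) and bonded at C2 to a 2,4,6-trimethoxyphenyl B ring. C2 is the only stereocentre, so nothing in the molecule can control it, and it is labile in two ways: base opens the ring by E1cB loss of the A-ring phenoxide, and acid ionises the C2–O1 bond to a trimethoxybenzylic cation. It must therefore be set by a reagent, late, and in a neutral medium. The B ring is substituted at both ortho positions, which shields C2 and makes the corresponding aryl-metal reagents slow to transfer and quick to protodemetalate. On the A ring the acyl carbon C4a lies between two phenolic oxygens, either of which can become O1, so the 6-prenyl series is as easy to enter as the 8-prenyl series; O5 must end as a free chelated phenol while O7 is a methyl ether. The prenyl alkene forbids hydrogenation, strong acid and unselective electrophiles, and the four aryl methyl ethers forbid Lewis-acidic dealkylation. The feature that opens a different route is C2 itself: it bears one hydrogen, the ring oxygen O1 and the B ring, and its neighbour C3 is an unsubstituted methylene next to the C4 carbonyl. Read backwards, C3 is the carbene carbon of an aryl diazomethyl ketone and C2 is the methylene of a 2,4,6-trimethoxybenzyl ether on the ortho oxygen; the atom 1,5 to the carbene carbon is O1, so the only C–H bond within reach is the benzylic one, and it is of the most hydridic kind (α to oxygen, benzylic, three methoxy donors).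

## Retrosynthesis

**13 ⇒ 12 (O5–Si).** The free 5-OH is masked to the end as a triisopropylsilyl ether. A free ortho phenol would destroy the diazoketone by O–H insertion, and of the usual phenol masks only a bulky silyl ether has no α-C–H bond, no allyl or benzyl group that could shift, and a shielded oxygen. The forward step must remove silicon without creating a phenoxide that could open the ring at C2.

**12 ⇒ 11 (C2–C3; key disconnection).** Cutting C2–C3 with return of a hydrogen to C2 gives diazoketone 11, which has no stereocentre and no heterocycle. The neighbouring cuts are weaker: C2–O1 leads to a reversible oxa-Michael closure whose reverse reaction is the racemisation pathway; C2–aryl needs a di-ortho-substituted aryl nucleophile; C4–C4a needs strong acid next to an ionisable C2. The forward reaction, a catalytic enantioselective C–H insertion of a rhodium carbene, must pick one of two enantiotopic benzylic hydrogens of an achiral ether and must beat capture of the carbene by an oxygen lone pair. It forms the C2–C3 bond irreversibly and without acid or base.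

**11 ⇒ 9 (C3=N2).** The diazo group is traced to the methyl of acetophenone 9 by deacylative diazo transfer through the trifluoroacetyl diketone 10. The acetyl group present from the first step thus serves as the latent carbene, and no carboxylic acid or acid chloride has to be made on an acid-labile ether.

**9 ⇒ 7 + 8 (O1–CH2).** The ether bond between O1 and the future C2 is cut to phenol 7 and commercial benzyl alcohol 8. The whole B ring arrives with C2 in one piece, and the choice of which oxygen becomes O1 is made here by which oxygen is free. The forward step must alkylate a hindered, chelated phenol at oxygen under neutral conditions.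

**7 ⇒ 6 (O5–Si).** The two phenols of 6 differ by one ortho substituent: the one next to the prenyl group is flanked on both sides, the other on one side only. A bulky silyl chloride should take the less hindered oxygen (the future O5) and leave the one next to the prenyl group (the future O1) free.

**6 ⇒ 3 ⇒ 1 + 2 (C8–prenyl, traced to an O–prenyl bond).** The C-prenyl bond is cut back to the aryl prenyl ether 3, a bond that is not in the target. Two consecutive [3,3] shifts (through dienones 4 and 5) carry the C5 unit from oxygen to the para carbon in the normal, unbranched orientation. Ether 3 comes from symmetrical 1 and prenyl bromide 2; the two phenols of 1 are equivalent, so the first alkylation poses no regiochemical question.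

## Roads not taken

Alternative 1: The most obvious cut is C2–O1, leading to the 2′-hydroxychalcone A1 (Claisen–Schmidt condensation of 6) and an intramolecular oxa-Michael closure, under base or with a bifunctional amine–thiourea catalyst. Both phenols of A1 flank the enone, so the 6-prenyl isomer A2 forms alongside unless one oxygen is masked. The closure is an equilibrium whose reverse step is the racemisation of the product, and unactivated hydroxychalcones respond poorly to such catalysts, more so when the di-ortho-substituted B ring twists the styrene out of conjugation. The usual remedy, an ester at C3 to activate the acceptor, ends in an acidic decarboxylation that the C2–O1 bond would not survive. The chosen plan fixes O1 by which oxygen carries the benzyl group and forms C2 irreversibly.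

Alternative 2: Cutting C2–C1′ gives chromone A3 and boronic acid A4, joined by Pd(II)- or Rh(I)-catalysed asymmetric conjugate arylation. A4 has two ortho methoxy groups: it protodeboronates readily and transmetalates slowly, and migratory insertion to a di-ortho-substituted aryl is hindered. A3 is an electron-rich, weak acceptor, and its own ring closure again has to choose between the two phenols. The chosen plan brings the B ring in as a benzyl alcohol and needs no aryl–metal species.

Alternative 3: Cutting the C2–H and C3–H bonds gives flavone A5, to be reduced by asymmetric CuH conjugate reduction or asymmetric hydrogenation. The β-carbon of A5 is fully substituted and carries a B ring held perpendicular with a methoxy group over each face, which is the worst case for hydride delivery. Hydrogenation catalysts would also touch the prenyl alkene. A5 itself needs an oxidative cyclisation of a chalcone that the prenyl group tolerates badly, so the route is longer and less selective than the chosen one.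

Key step: step 6

Assumption: the sense of induction of the dirhodium catalyst in step 6 cannot be predicted with confidence for this substrate; the enantiomer of the tert-leucine-derived catalyst to be used is the one leading to (2S)-12.

## Route

Step 1
Reactants: 1 1-(2,6-dihydroxy-4-methoxyphenyl)ethan-1-one; 2 1-bromo-3-methylbut-2-ene (prenyl bromide)
Product: 3 1-[2-hydroxy-4-methoxy-6-(3-methylbut-2-en-1-yloxy)phenyl]ethan-1-one
Conditions: K2CO3 (1.2 equiv), 2 (1.05 equiv), acetone, reflux
Reagents that add atoms: none
Why: Williamson ether synthesis; the two phenols of 1 are equivalent, and after the first alkylation the remaining phenol is locked in the hydrogen bond to the ketone, which should stop the reaction at the mono-ether; acetone favours O- over C-alkylation.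

Step 2
Reactants: 3 1-[2-hydroxy-4-methoxy-6-(3-methylbut-2-en-1-yloxy)phenyl]ethan-1-one
Product: 6 1-[2,6-dihydroxy-4-methoxy-3-(3-methylbut-2-en-1-yl)phenyl]ethan-1-one, via ortho-Claisen dienone 4 (not isolated), via Cope dienone 5 (not isolated)
Conditions: Eu(fod)3 (10 mol %), NaHCO3, PhCl, 85 °C
Reagents that add atoms: none
Why: Europium(III)-catalysed aromatic Claisen rearrangement followed by Cope rearrangement: the first [3,3] shift places a 1,1-dimethylallyl group on the free ortho carbon (4), the second carries it to the para carbon as a normal prenyl group (5), and enolisation gives 6; the sequence is established for prenyl ethers of ortho-acylphenols, where the ketone and ether oxygens chelate the metal.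

Step 3
Reactants: 6 1-[2,6-dihydroxy-4-methoxy-3-(3-methylbut-2-en-1-yl)phenyl]ethan-1-one
Product: 7 1-[2-hydroxy-4-methoxy-3-(3-methylbut-2-en-1-yl)-6-(triisopropylsilyloxy)phenyl]ethan-1-one
Conditions: TIPSCl (1.1 equiv), imidazole, DMAP (cat.), DMF, 0 °C to rt
Reagents that add atoms: triisopropylsilyl chloride, CC(C)[Si](Cl)(C(C)C)C(C)C
Why: Silylation under steric control: the 6-OH has one ortho neighbour (acetyl), the 2-OH is flanked by acetyl and the prenyl CH2, so the bulky silyl chloride should take the 6-OH; the remaining phenol is then chelated and resists a second silylation.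

Step 4
Reactants: 7 1-[2-hydroxy-4-methoxy-3-(3-methylbut-2-en-1-yl)-6-(triisopropylsilyloxy)phenyl]ethan-1-one; 8 (2,4,6-trimethoxyphenyl)methanol
Product: 9 1-[4-methoxy-3-(3-methylbut-2-en-1-yl)-2-[(2,4,6-trimethoxyphenyl)methoxy]-6-(triisopropylsilyloxy)phenyl]ethan-1-one
Conditions: PPh3, DIAD, toluene, 0 °C to rt; chromatography on Et3N-deactivated silica
Reagents that add atoms: none
Why: Mitsunobu etherification of a phenol with a primary benzylic alcohol; it is neutral, avoids the unstable trimethoxybenzyl halide, and is known to alkylate chelated ortho-acylphenols at oxygen.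

Step 5
Reactants: 9 1-[4-methoxy-3-(3-methylbut-2-en-1-yl)-2-[(2,4,6-trimethoxyphenyl)methoxy]-6-(triisopropylsilyloxy)phenyl]ethan-1-one
Product: 11 2-diazo-1-[4-methoxy-3-(3-methylbut-2-en-1-yl)-2-[(2,4,6-trimethoxyphenyl)methoxy]-6-(triisopropylsilyloxy)phenyl]ethan-1-one, via trifluoroacetyl diketone 10 (not isolated)
Conditions: (a) LiHMDS, THF, −78 °C, then CF3CO2CH2CF3; aq. NH4Cl; (b) MsN3, Et3N, H2O (1 equiv), MeCN, rt
Reagents that add atoms: methanesulfonyl azide, CS(=O)(=O)N=[N+]=[N-] (the two nitrogen atoms of 11); 2,2,2-trifluoroethyl trifluoroacetate, O=C(OCC(F)(F)F)C(F)(F)F (the trifluoroacetyl group of 10 only, lost again in stage b)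
Why: Detrifluoroacetylative (Regitz-type deacylative) diazo transfer: the methyl ketone enolate is acylated to diketone 10, whose activated methylene accepts the diazo group while the trifluoroacetyl group leaves as the sulfonyl amide; the medium is basic throughout, which the acid-labile benzyl ether, the silyl ether and the alkene tolerate.

Step 6
Reactants: 11 2-diazo-1-[4-methoxy-3-(3-methylbut-2-en-1-yl)-2-[(2,4,6-trimethoxyphenyl)methoxy]-6-(triisopropylsilyloxy)phenyl]ethan-1-one
Product: 12 (2S)-7-methoxy-8-(3-methylbut-2-en-1-yl)-5-(triisopropylsilyloxy)-2-(2,4,6-trimethoxyphenyl)-2,3-dihydro-4H-chromen-4-one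
Conditions: Rh2(PTTL)4 [dirhodium tetrakis(N-phthaloyl-tert-leucinate)] (1 mol %, whichever enantiomer leads to (2S)-12), CH2Cl2, 4 Å MS, 0 °C, slow addition of 11
Reagents that add atoms: none
Why: Loss of N2 from 11 at the dirhodium centre gives an electrophilic acylcarbene held in the chiral ligand pocket; the closest known reaction type is the Rh(II)-carboxylate-catalysed intramolecular C–H insertion of 2-alkoxyaryl α-diazoketones into the ether O–CH2 bond, which gives chroman-4-ones and responds to chiral carboxylate ligands. The pyranone ring closes at C2–C3 by 1,6-insertion through a chair-like six-membered transition state in which hydride-like transfer from the benzylic carbon to the carbene carbon and C–C bond formation are concerted, so the new bond takes the place of the hydrogen that is removed. C2 is therefore set by the choice between the two enantiotopic benzylic hydrogens of an achiral ether, and the element of control is the catalyst: its phthalimido walls open one face of the carbene, the A-ring tether fixes the line of approach, and the B ring takes the pseudo-equatorial place. Two selectivities are needed: site selectivity (insertion against capture of the carbene by an ether oxygen with [1,2]-shift of the benzyl group) and selection between the enantiotopic hydrogens. The substrate supports the first in four ways: the atom 1,5 to the carbene carbon is O1, so no five-membered insertion exists; the benzylic C–H is activated by O1 and three methoxy donors; O1 is a poorly basic acylaryl ether oxygen wedged between the prenyl and acyl groups, which turns its CH2 out of the ring plane towards the twisted ketone; and the silyloxy oxygen is shielded and has no α-hydrogen, while the meta-placed prenyl alkene cannot reach the carbene. The medium contains neither acid nor base, so neither racemisation pathway of the flavanone is open.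

Step 7
Reactants: 12 (2S)-7-methoxy-8-(3-methylbut-2-en-1-yl)-5-(triisopropylsilyloxy)-2-(2,4,6-trimethoxyphenyl)-2,3-dihydro-4H-chromen-4-one
Product: 13 (2S)-5-hydroxy-7-methoxy-8-(3-methylbut-2-en-1-yl)-2-(2,4,6-trimethoxyphenyl)-2,3-dihydro-4H-chromen-4-one (target)
Conditions: TBAF (1.1 equiv), AcOH (1.2 equiv), THF, 0 °C, short reaction time
Reagents that add atoms: none
Why: Fluoride cleavage of an aryl silyl ether peri to a carbonyl; the acetic acid buffer should deliver the phenol protonated and hydrogen-bonded to C4=O, so that no phenoxide is present to start the E1cB ring opening and no acid strong enough to ionise C2–O1; C2 is not touched.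

## Compound list

1 | 1-(2,6-dihydroxy-4-methoxyphenyl)ethan-1-one | CC(=O)c1c(O)cc(OC)cc1O | starting material
2 | 1-bromo-3-methylbut-2-ene (prenyl bromide) | CC(C)=CCBr | starting material
3 | 1-[2-hydroxy-4-methoxy-6-(3-methylbut-2-en-1-yloxy)phenyl]ethan-1-one | CC(=O)c1c(O)cc(OC)cc1OCC=C(C)C | intermediate
4 | 2-acetyl-3-hydroxy-5-methoxy-6-(2-methylbut-3-en-2-yl)cyclohexa-2,4-dien-1-one (racemic, ortho-Claisen dienone) | CC(=O)C1=C(O)C=C(OC)C(C(C)(C)C=C)C1=O | intermediate (not isolated)
5 | 2-acetyl-3-hydroxy-5-methoxy-4-(3-methylbut-2-en-1-yl)cyclohexa-2,5-dien-1-one (racemic, Cope dienone) | CC(=O)C1=C(O)C(CC=C(C)C)C(OC)=CC1=O | intermediate (not isolated)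
6 | 1-[2,6-dihydroxy-4-methoxy-3-(3-methylbut-2-en-1-yl)phenyl]ethan-1-one | CC(=O)c1c(O)cc(OC)c(CC=C(C)C)c1O | intermediate
7 | 1-[2-hydroxy-4-methoxy-3-(3-methylbut-2-en-1-yl)-6-(triisopropylsilyloxy)phenyl]ethan-1-one | CC(=O)c1c(O[Si](C(C)C)(C(C)C)C(C)C)cc(OC)c(CC=C(C)C)c1O | intermediate
8 | (2,4,6-trimethoxyphenyl)methanol | COc1cc(OC)c(CO)c(OC)c1 | starting material
9 | 1-[4-methoxy-3-(3-methylbut-2-en-1-yl)-2-[(2,4,6-trimethoxyphenyl)methoxy]-6-(triisopropylsilyloxy)phenyl]ethan-1-one | CC(=O)c1c(O[Si](C(C)C)(C(C)C)C(C)C)cc(OC)c(CC=C(C)C)c1OCc1c(OC)cc(OC)cc1OC | intermediate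
10 | 4,4,4-trifluoro-1-[4-methoxy-3-(3-methylbut-2-en-1-yl)-2-[(2,4,6-trimethoxyphenyl)methoxy]-6-(triisopropylsilyloxy)phenyl]butane-1,3-dione | O=C(CC(=O)C(F)(F)F)c1c(O[Si](C(C)C)(C(C)C)C(C)C)cc(OC)c(CC=C(C)C)c1OCc1c(OC)cc(OC)cc1OC | intermediate (not isolated)
11 | 2-diazo-1-[4-methoxy-3-(3-methylbut-2-en-1-yl)-2-[(2,4,6-trimethoxyphenyl)methoxy]-6-(triisopropylsilyloxy)phenyl]ethan-1-one | [N-]=[N+]=CC(=O)c1c(O[Si](C(C)C)(C(C)C)C(C)C)cc(OC)c(CC=C(C)C)c1OCc1c(OC)cc(OC)cc1OC | intermediate
12 | (2S)-7-methoxy-8-(3-methylbut-2-en-1-yl)-5-(triisopropylsilyloxy)-2-(2,4,6-trimethoxyphenyl)-2,3-dihydro-4H-chromen-4-one | COc1cc(OC)c([C@@H]2CC(=O)c3c(O[Si](C(C)C)(C(C)C)C(C)C)cc(OC)c(CC=C(C)C)c3O2)c(OC)c1 | intermediate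
13 | (2S)-5-hydroxy-7-methoxy-8-(3-methylbut-2-en-1-yl)-2-(2,4,6-trimethoxyphenyl)-2,3-dihydro-4H-chromen-4-one | COc1cc(OC)c([C@@H]2CC(=O)c3c(O)cc(OC)c(CC=C(C)C)c3O2)c(OC)c1 | target

## Step count and least certain steps

Total step count: 7. Longest linear sequence: 7 steps (1 to 13).

**Step 6 (key step).** Two things may go wrong. The carbene may be captured by the lone pair of O1 and the trimethoxybenzyl group may then shift from oxygen to carbon (Stevens-type [1,2]-shift with ring contraction), because this benzyl group is as good a migrating group as its C–H bond is a hydride donor. Hydride transfer may also run ahead of C–C bond formation, so that an ion pair closes with little catalyst control and the choice between the enantiotopic hydrogens is poor; a carbene without a second substituent gives the ligand little to hold. Fallback, by known chemistry, from 3 to 13: Claisen–Schmidt condensation of 3 with commercial 2,4,6-trimethoxybenzaldehyde (KOH, EtOH) would give the chalcone (E)-1-[2-hydroxy-4-methoxy-6-(3-methylbut-2-en-1-yloxy)phenyl]-3-(2,4,6-trimethoxyphenyl)prop-2-en-1-one F1, in which only one phenol is free. Closure with NaOAc in EtOH would give the racemic 5-O-prenylflavanone F2, and the Eu(fod)3-catalysed Claisen–Cope sequence would carry the prenyl group to C8 and free the 5-OH to give the racemic target F3. Kinetic resolution by Ru(II)–TsDPEN transfer hydrogenation (HCO2H/Et3N), with the catalyst antipode that reduces the (2R)-ketone to the cis-flavan-4-ol F4, would leave (2S)-13.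

**Step 3.** Discrimination between the two phenols may be poor, or double silylation may occur, since both are chelated to the same carbonyl and differ only by one ortho substituent. Fallback from 3 to 7, in which the sigmatropic shift sets the difference: acetylation of 3 (Ac2O, pyridine) to the aryl acetate F5; Claisen–Cope rearrangement to F6, which frees only the oxygen remote from the prenyl group; silylation of that single phenol to F7; removal of the aryl acetate with NH3 in MeOH at 0 °C to give 7.

**Step 4.** The hindered, chelated phenol may react slowly while the activated benzyl alcohol ionises, leading to C-benzylation of the electron-rich A ring or alkylation of the hydrazide by-product. Fallback from 3 to 9, which makes the ether on the unhindered phenol before the prenyl group is in place: Mitsunobu reaction of 3 with 8 to the bis-ether 1-[4-methoxy-2-(3-methylbut-2-en-1-yloxy)-6-[(2,4,6-trimethoxyphenyl)methoxy]phenyl]ethan-1-one F8; Claisen–Cope rearrangement (Eu(fod)3 with NaHCO3, or thermally in N,N-diethylaniline) to F9, in which the prenyl group arrives next to the benzyloxy-bearing carbon; silylation of the freed phenol to give 9. This path bypasses 6 and 7 but exposes the acid-sensitive benzyl ether to the rearrangement conditions, which is why it is not the main route.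

**Step 2.** The ortho dienone 4 may enolise before the Cope shift, so that the branched 1,1-dimethylallyl phenol accumulates, and the free phenol of 3 may bind europium and slow the catalysis. Fallback from 1 to 6: direct nuclear prenylation of 1 with 2 in aqueous KOH at 0 °C; the two free ring positions of 1 are equivalent, so a single C-prenyl product is possible, at the cost of competing O- and double alkylation.

**Step 7.** Enantiomeric purity may erode through phenoxide-triggered ring opening and reclosure if the fluoride is not fully buffered. Fallback from 13 (partly racemised) back to 13: the same transfer-hydrogenation kinetic resolution as above would convert the (2R) portion to the cis-flavan-4-ol F10 (the same structure as F4), leaving (2S)-13.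

## Further compounds

F1 | step 6 | (E)-1-[2-hydroxy-4-methoxy-6-(3-methylbut-2-en-1-yloxy)phenyl]-3-(2,4,6-trimethoxyphenyl)prop-2-en-1-one | COc1cc(OC)c(/C=C/C(=O)c2c(O)cc(OC)cc2OCC=C(C)C)c(OC)c1
F2 | step 6 | rac-7-methoxy-5-(3-methylbut-2-en-1-yloxy)-2-(2,4,6-trimethoxyphenyl)-2,3-dihydro-4H-chromen-4-one | COc1cc(OC)c(C2CC(=O)c3c(OCC=C(C)C)cc(OC)cc3O2)c(OC)c1
F3 | step 6 | rac-5-hydroxy-7-methoxy-8-(3-methylbut-2-en-1-yl)-2-(2,4,6-trimethoxyphenyl)-2,3-dihydro-4H-chromen-4-one | COc1cc(OC)c(C2CC(=O)c3c(O)cc(OC)c(CC=C(C)C)c3O2)c(OC)c1
F4 | step 6 | (2R,4R)-7-methoxy-8-(3-methylbut-2-en-1-yl)-2-(2,4,6-trimethoxyphenyl)chromane-4,5-diol | COc1cc(OC)c([C@H]2C[C@@H](O)c3c(O)cc(OC)c(CC=C(C)C)c3O2)c(OC)c1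
F5 | step 3 | 2-acetyl-5-methoxy-3-(3-methylbut-2-en-1-yloxy)phenyl acetate | CC(=O)Oc1cc(OC)cc(OCC=C(C)C)c1C(C)=O
F6 | step 3 | 2-acetyl-3-hydroxy-5-methoxy-6-(3-methylbut-2-en-1-yl)phenyl acetate | CC(=O)Oc1c(CC=C(C)C)c(OC)cc(O)c1C(C)=O
F7 | step 3 | 2-acetyl-5-methoxy-6-(3-methylbut-2-en-1-yl)-3-(triisopropylsilyloxy)phenyl acetate | CC(=O)Oc1c(CC=C(C)C)c(OC)cc(O[Si](C(C)C)(C(C)C)C(C)C)c1C(C)=O
F8 | step 4 | 1-[4-methoxy-2-(3-methylbut-2-en-1-yloxy)-6-[(2,4,6-trimethoxyphenyl)methoxy]phenyl]ethan-1-one | CC(=O)c1c(OCC=C(C)C)cc(OC)cc1OCc1c(OC)cc(OC)cc1OC
F9 | step 4 | 1-[6-hydroxy-4-methoxy-3-(3-methylbut-2-en-1-yl)-2-[(2,4,6-trimethoxyphenyl)methoxy]phenyl]ethan-1-one | CC(=O)c1c(O)cc(OC)c(CC=C(C)C)c1OCc1c(OC)cc(OC)cc1OC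
F0 | step 2 | none | none
F10 | step 7 | (2R,4R)-7-methoxy-8-(3-methylbut-2-en-1-yl)-2-(2,4,6-trimethoxyphenyl)chromane-4,5-diol | COc1cc(OC)c([C@H]2C[C@@H](O)c3c(O)cc(OC)c(CC=C(C)C)c3O2)c(OC)c1
A1 | alternative 1 | (E)-1-[2,6-dihydroxy-4-methoxy-3-(3-methylbut-2-en-1-yl)phenyl]-3-(2,4,6-trimethoxyphenyl)prop-2-en-1-one | COc1cc(OC)c(/C=C/C(=O)c2c(O)cc(OC)c(CC=C(C)C)c2O)c(OC)c1
A2 | alternative 1 | rac-5-hydroxy-7-methoxy-6-(3-methylbut-2-en-1-yl)-2-(2,4,6-trimethoxyphenyl)-2,3-dihydro-4H-chromen-4-one | COc1cc(OC)c(C2CC(=O)c3c(O)c(CC=C(C)C)c(OC)cc3O2)c(OC)c1
A3 | alternative 2 | 5-hydroxy-7-methoxy-8-(3-methylbut-2-en-1-yl)-4H-chromen-4-one | O=c1ccoc2c(CC=C(C)C)c(OC)cc(O)c12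
A4 | alternative 2 | (2,4,6-trimethoxyphenyl)boronic acid | COc1cc(OC)c(B(O)O)c(OC)c1
A5 | alternative 3 | 5-hydroxy-7-methoxy-8-(3-methylbut-2-en-1-yl)-2-(2,4,6-trimethoxyphenyl)-4H-chromen-4-one | COc1cc(OC)c(-c2cc(=O)c3c(O)cc(OC)c(CC=C(C)C)c3o2)c(OC)c1
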